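**Strategy.** Everything rests on cutting ring A at C4=C5. C2 of that ring (C1 = CMe2, C6 = CH bearing the polyene) carries two three-carbon arms, the ring segment C3–C4= and the prenyl CH2–CH=, that differ only beyond their alkene carbons, so a C2 with two allyl groups is a prochiral equivalent. One ring-closing metathesis on triene 16 (C6 stereodefined, with silyloxymethyl and (E)-but-2-en-2-yl groups; CMe2 at C1; two allyls at C2) closes ring A, forms C4=C5 and fixes C2 cis to C6. The spare allyl then becomes prenyl (ring A) or the hydroxyprenyl arm of ring B, whose C6' is epimerised to the 2',6'-trans series before a C20 + C10 + C20 Wittig assembly.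

Key step: step 11

Remarks on the chemistry (one line each):
- Ring positions use carotenoid numbering (C1 = CMe2, C2 = CH with the C5 arm, C3 = CH2, C4=C5(Me), C6 = CH bearing C7; primes for ring B).
- The target is (2S,6R,2'R,6'S): ring A is 2,6-cis, ring B is 2',6'-trans, with the same spatial sense at C2/C2' and the opposite sense at C6/C6'; ring B is therefore made from the same cis ring by deliberate C6 epimerisation.
- The C7 oxygen is carried as a silyl ether from step 2, because an acetate there would enolise and is itself an allyl ester under Ireland–Claisen conditions.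
- Two allyl groups on one carbon also close on each other to a cyclopentene; step 11 is run under ethylene so that this closure stays reversible.
- Assumption: all-E 2,7-dimethylocta-2,4,6-trienedial (28) is taken as a commercial building block.

**Step 1**
Reactants: 1 (E)-4-acetoxy-2-methylbut-2-enal
Product: 2 (2E)-3-methylpent-2-ene-1,4-diol (racemic)
Conditions: MeMgBr (3.5 equiv), THF, −78 → 0 °C; aq. NH4Cl
Reagents that add atoms: methylmagnesium bromide, C[Mg]Br
Why: Grignard 1,2-addition to the enal, with the excess reagent cleaving the acetate by double addition, should give the diol with the E alkene untouched.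

**Step 2**
Reactants: 2 (2E)-3-methylpent-2-ene-1,4-diol
Product: 3 (3E)-5-[(tert-butyldimethylsilyl)oxy]-3-methylpent-3-en-2-ol (racemic)
Conditions: TBSCl (1.0 equiv), imidazole, CH2Cl2, −20 → 0 °C
Reagents that add atoms: tert-butyldimethylsilyl chloride, CC(C)(C)[Si](C)(C)Cl
Why: Selective silylation, since the primary allylic hydroxyl reacts much faster than the secondary one at low temperature.

**Step 3**
Reactants: 3 (3E)-5-[(tert-butyldimethylsilyl)oxy]-3-methylpent-3-en-2-ol
Product: 4 (3E)-5-[(tert-butyldimethylsilyl)oxy]-3-methylpent-3-en-2-one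
Conditions: MnO2 (activated, excess), CH2Cl2, 25 °C
Reagents that add atoms: none
Why: MnO2 oxidation of a secondary allylic alcohol to the enone is mild and should leave the silyl ether and the alkene geometry intact.

**Step 4**
Reactants: 4 (3E)-5-[(tert-butyldimethylsilyl)oxy]-3-methylpent-3-en-2-one
Product: 5 (2S,3E)-5-[(tert-butyldimethylsilyl)oxy]-3-methylpent-3-en-2-ol
Conditions: (R)-2-methyl-CBS-oxazaborolidine (15 mol%), catecholborane, toluene, −78 °C; MeOH, then aq. NaOH wash
Reagents that add atoms: none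
Why: Corey–Bakshi–Shibata reduction, in which the trisubstituted alkenyl group acts as the large substituent so that the (R)-catalyst should deliver hydride to give the (S)-carbinol, while catecholborane at −78 °C avoids hydroboration.

**Step 5**
Reactants: 5 (2S,3E)-5-[(tert-butyldimethylsilyl)oxy]-3-methylpent-3-en-2-ol; 6 isobutyryl chloride
Product: 7 (2S,3E)-5-[(tert-butyldimethylsilyl)oxy]-3-methylpent-3-en-2-yl 2-methylpropanoate
Conditions: pyridine, DMAP (cat.), CH2Cl2, 0 → 25 °C
Reagents that add atoms: none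
Why: DMAP-catalysed acylation of the secondary alcohol proceeds with retention at the carbinol carbon.

**Step 6**
Reactants: 7 (2S,3E)-5-[(tert-butyldimethylsilyl)oxy]-3-methylpent-3-en-2-yl 2-methylpropanoate
Product: 10 (3R,4E)-3-{[(tert-butyldimethylsilyl)oxy]methyl}-2,2,4-trimethylhex-4-enoic acid, via silyl ketene acetal 8 (not isolated), via trimethylsilyl ester 9 (not isolated)
Conditions: LDA (LiNiPr2), THF, −78 °C; Me3SiCl; −78 → 60 °C; aq. citric acid work-up
Reagents that add atoms: none
Why: Ireland–Claisen rearrangement, in which the gem-dimethyl ketene acetal has no E/Z issue and the chair transition state with the carbinol methyl equatorial should transfer the (S) centre through the (E)-alkene to give (R)-C6, the quaternary C1 and the (E)-but-2-en-2-yl group.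

**Step 7**
Reactants: 10 (3R,4E)-3-{[(tert-butyldimethylsilyl)oxy]methyl}-2,2,4-trimethylhex-4-enoic acid
Product: 11 methyl (3R,4E)-3-{[(tert-butyldimethylsilyl)oxy]methyl}-2,2,4-trimethylhex-4-enoate
Conditions: MeI, K2CO3, DMF, 25 °C
Reagents that add atoms: methyl iodide, CI
Why: Carboxylate O-alkylation (SN2 on MeI) esterifies the hindered acid without touching the stereocentre.

**Step 8**
Reactants: 11 methyl (3R,4E)-3-{[(tert-butyldimethylsilyl)oxy]methyl}-2,2,4-trimethylhex-4-enoate; 12 allylmagnesium bromide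
Product: 14 (6R,7E)-4-allyl-6-{[(tert-butyldimethylsilyl)oxy]methyl}-5,5,7-trimethylnona-1,7-dien-4-ol, via allyl ketone 13 (not isolated)
Conditions: allylMgBr (3 equiv), Et2O, 0 → 25 °C; aq. NH4Cl
Reagents that add atoms: allylmagnesium bromide (second equivalent), C=CC[Mg]Br
Why: Double Grignard addition to an ester, in which the first equivalent of 12 expels methoxide to give allyl ketone 13 and the second adds at once to this more electrophilic ketone, both through the six-membered allyl-transfer transition state that lets allylmagnesium bromide reach even a neopentyl-type carbonyl; the carbinol carbon carries two identical allyl groups and is not a stereocentre.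

**Step 9**
Reactants: 14 (6R,7E)-4-allyl-6-{[(tert-butyldimethylsilyl)oxy]methyl}-5,5,7-trimethylnona-1,7-dien-4-ol
Product: 15 (6R,7E)-4-allyl-6-{[(tert-butyldimethylsilyl)oxy]methyl}-5,5,7-trimethylnona-1,7-dien-4-yl methyl oxalate
Conditions: n-BuLi, THF, −78 °C; ClC(O)CO2Me, −78 → 0 °C
Reagents that add atoms: methyl chlorooxoacetate, COC(=O)C(=O)Cl
Why: O-Acylation of the lithium alkoxide with the small, very reactive acid chloride should give the tertiary methyl oxalate needed for radical C–O cleavage.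

**Step 10**
Reactants: 15 (6R,7E)-4-allyl-6-{[(tert-butyldimethylsilyl)oxy]methyl}-5,5,7-trimethylnona-1,7-dien-4-yl methyl oxalate
Product: 16 (6R,7E)-4-allyl-6-{[(tert-butyldimethylsilyl)oxy]methyl}-5,5,7-trimethylnona-1,7-diene
Conditions: Bu3SnH (0.5 M), AIBN, toluene, 110 °C
Reagents that add atoms: none
Why: Dolan–MacMillan radical deoxygenation of a tertiary methyl oxalate, in which the tertiary C2 radical has no productive cyclisation open (3-exo reversible, 4-exo and 5-endo slow) and is quenched by concentrated Bu3SnH to a CH with two identical allyl groups, so no stereocentre arises.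

**Step 11**
Reactants: 16 (6R,7E)-4-allyl-6-{[(tert-butyldimethylsilyl)oxy]methyl}-5,5,7-trimethylnona-1,7-diene
Product: 18 tert-butyl{[(1R,5S)-5-allyl-2,6,6-trimethylcyclohex-2-en-1-yl]methoxy}dimethylsilane (2,6-cis; C2 S, C6 R), via cyclopentene 17 (not isolated)
Conditions: second-generation Hoveyda–Grubbs catalyst (H2IMes)Cl2Ru(=CH-C6H4-2-OiPr) (10 mol%), toluene (0.005 M), ethylene (1 atm), 80 °C; then argon sparge
Reagents that add atoms: ethylene, C=C (its CH2 can end as the terminal CH2 of the spare allyl when 17 reopens)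
Why: Ring-closing olefin metathesis: the ruthenium alkylidene loads on a terminal allyl, and although closure onto the other allyl gives cyclopentene 17 fastest, that ring is reopened by the methylidene under ethylene, whereas [2+2] addition of the allyl alkylidene to the C5 alkene and cycloreversion (loss of ethylidene, hence propene) gives the trisubstituted cyclohexene irreversibly, so the material should drain into 18. The closest known reaction types are ring-closing metathesis to trisubstituted cyclohexenes, diastereotopic-group-selective metathesis of trienes and ring-rearrangement metathesis of cyclopentenes. Ring A closes in a six-membered mode by forming C4=C5, with C3 and C4 supplied by one allyl arm of C2. The new stereocentre C2 is controlled by C6: alkylidene exchange between the two allyls is fast, so the outcome is set in the two diastereomeric chair-like closures, and the one with the spare allyl on C2 and CH2OTBS on C6 both equatorial, turned away from the ruthenacyclobutane at C4–C5 and without a syn-axial pair across C1, leads to the 2,6-cis ring. Two selectivities are needed: six- over five-membered closure, secured by the reversibility of 17 and the inertness of the product alkene, and cis over trans, secured by the bulky silyloxymethyl group at C6 next to CMe2.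

**Step 12**
Reactants: 18 tert-butyl{[(1R,5S)-5-allyl-2,6,6-trimethylcyclohex-2-en-1-yl]methoxy}dimethylsilane; 19 2-methylbut-2-ene
Product: 20 tert-butyldimethyl{[(1R,5S)-2,6,6-trimethyl-5-(3-methylbut-2-en-1-yl)cyclohex-2-en-1-yl]methoxy}silane
Conditions: 19 (excess, co-solvent), second-generation Grubbs catalyst (H2IMes)(PCy3)Cl2Ru=CHPh (3 mol%), CH2Cl2, 40 °C
Reagents that add atoms: none
Why: Olefin cross-metathesis of the terminal allyl with 2-methylbut-2-ene turns CH=CH2 into CH=CMe2, while the trisubstituted ring alkene is inert.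

**Step 13**
Reactants: 20 tert-butyldimethyl{[(1R,5S)-2,6,6-trimethyl-5-(3-methylbut-2-en-1-yl)cyclohex-2-en-1-yl]methoxy}silane
Product: 21 [(1R,5S)-2,6,6-trimethyl-5-(3-methylbut-2-en-1-yl)cyclohex-2-en-1-yl]methanol
Conditions: Bu4NF, THF, 25 °C
Reagents that add atoms: none
Why: Fluoride-mediated desilylation releases the primary alcohol without affecting the alkenes or the stereocentres.

**Step 14**
Reactants: 21 [(1R,5S)-2,6,6-trimethyl-5-(3-methylbut-2-en-1-yl)cyclohex-2-en-1-yl]methanol
Product: 22 (1R,5S)-2,6,6-trimethyl-5-(3-methylbut-2-en-1-yl)cyclohex-2-ene-1-carbaldehyde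
Conditions: Dess–Martin periodinane, NaHCO3, CH2Cl2, 0 °C; used at once
Reagents that add atoms: none
Why: Dess–Martin oxidation under bicarbonate buffer forms the β,γ-unsaturated aldehyde without base, so the cis C6 centre and the C4=C5 position should be preserved.

**Step 15**
Reactants: 22 (1R,5S)-2,6,6-trimethyl-5-(3-methylbut-2-en-1-yl)cyclohex-2-ene-1-carbaldehyde; 23 1-(triphenylphosphoranylidene)propan-2-one
Product: 24 (3E)-4-[(1R,5S)-2,6,6-trimethyl-5-(3-methylbut-2-en-1-yl)cyclohex-2-en-1-yl]but-3-en-2-one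
Conditions: 23 (3 equiv), toluene, 90 °C
Reagents that add atoms: none
Why: Wittig olefination with a stabilised, nearly non-basic ylide should give the (E)-enone without enolising the epimerisable aldehyde.

**Step 16**
Reactants: 24 (3E)-4-[(1R,5S)-2,6,6-trimethyl-5-(3-methylbut-2-en-1-yl)cyclohex-2-en-1-yl]but-3-en-2-one; 25 vinylmagnesium bromide
Product: 26 (1E)-3-methyl-1-[(1R,5S)-2,6,6-trimethyl-5-(3-methylbut-2-en-1-yl)cyclohex-2-en-1-yl]penta-1,4-dien-3-ol (both C3 epimers)
Conditions: vinylMgBr (1.3 equiv), THF, −78 → −20 °C; aq. NH4Cl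
Reagents that add atoms: none
Why: Grignard 1,2-addition to the methyl enone at low temperature outpaces γ-deprotonation, and both carbinol epimers converge in the next step.

**Step 17**
Reactants: 26 (1E)-3-methyl-1-[(1R,5S)-2,6,6-trimethyl-5-(3-methylbut-2-en-1-yl)cyclohex-2-en-1-yl]penta-1,4-dien-3-ol
Product: 27 {(2E,4E)-3-methyl-5-[(1R,5S)-2,6,6-trimethyl-5-(3-methylbut-2-en-1-yl)cyclohex-2-en-1-yl]penta-2,4-dien-1-yl}triphenylphosphonium bromide
Conditions: PPh3·HBr, MeOH/CH2Cl2, 0 → 25 °C; crystallisation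
Reagents that add atoms: triphenylphosphine hydrobromide, [Br-].[PH+](c1ccccc1)(c1ccccc1)c1ccccc1
Why: Phosphonium salt formation with allylic transposition (SN1-type ionisation and capture of the pentadienyl cation by PPh3 at its terminal carbon), the standard entry to ionylidene-ethyl Wittig salts.

**Step 18**
Reactants: 27 ring A phosphonium bromide; 28 (2E,4E,6E)-2,7-dimethylocta-2,4,6-trienedial (3 equiv)
Product: 29 (2E,4E,6E,8E,10E,12E)-2,7,11-trimethyl-13-[(1R,5S)-2,6,6-trimethyl-5-(3-methylbut-2-en-1-yl)cyclohex-2-en-1-yl]trideca-2,4,6,8,10,12-hexaenal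
Conditions: 1,2-epoxybutane, EtOH, 70 °C, slow addition of 27; then heptane, 90 °C (E/Z isomerisation)
Reagents that add atoms: none
Why: Wittig olefination with the dialdehyde in excess should stop at mono-condensation, the epoxide generates the ylide under neutral conditions that protect the cis C6 centre, and heating brings the new C11=C12 bond to E.

**Step 19**
Reactants: 18 tert-butyl{[(1R,5S)-5-allyl-2,6,6-trimethylcyclohex-2-en-1-yl]methoxy}dimethylsilane; 30 methyl methacrylate
Product: 31 methyl (2E)-4-[(1R,5R)-5-{[(tert-butyldimethylsilyl)oxy]methyl}-4,6,6-trimethylcyclohex-3-en-1-yl]-2-methylbut-2-enoate (2,6-cis; C2 R, C6 R)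
Conditions: 30 (10 equiv), second-generation Grubbs catalyst (H2IMes)(PCy3)Cl2Ru=CHPh (5 mol%), CH2Cl2, 40 °C
Reagents that add atoms: none
Why: Cross-metathesis of a terminal alkene with methyl methacrylate gives the trisubstituted (E)-enoate under thermodynamic control, which fixes the E geometry of the future hydroxyprenyl arm.

**Step 20**
Reactants: 31 methyl (2E)-4-[(1R,5R)-5-{[(tert-butyldimethylsilyl)oxy]methyl}-4,6,6-trimethylcyclohex-3-en-1-yl]-2-methylbut-2-enoate
Product: 32 methyl (2E)-4-[(1R,5R)-5-(hydroxymethyl)-4,6,6-trimethylcyclohex-3-en-1-yl]-2-methylbut-2-enoate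
Conditions: Bu4NF, AcOH (buffer), THF, 25 °C
Reagents that add atoms: none
Why: Buffered fluoride desilylation frees the primary alcohol and leaves the methyl enoate intact.

**Step 21**
Reactants: 32 methyl (2E)-4-[(1R,5R)-5-(hydroxymethyl)-4,6,6-trimethylcyclohex-3-en-1-yl]-2-methylbut-2-enoate
Product: 33 methyl (2E)-4-[(1R,5R)-5-formyl-4,6,6-trimethylcyclohex-3-en-1-yl]-2-methylbut-2-enoate
Conditions: Dess–Martin periodinane, NaHCO3, CH2Cl2, 0 °C; used at once
Reagents that add atoms: none
Why: Dess–Martin oxidation gives the aldehyde under non-basic conditions compatible with the enoate.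

**Step 22**
Reactants: 33 methyl (2E)-4-[(1R,5R)-5-formyl-4,6,6-trimethylcyclohex-3-en-1-yl]-2-methylbut-2-enoate; 23 1-(triphenylphosphoranylidene)propan-2-one
Product: 34 methyl (2E)-2-methyl-4-{(1R,5R)-4,6,6-trimethyl-5-[(1E)-3-oxobut-1-en-1-yl]cyclohex-3-en-1-yl}but-2-enoate (2,6-cis)
Conditions: 23 (3 equiv), toluene, 90 °C
Reagents that add atoms: none
Why: Wittig olefination with the stabilised ylide gives the (E)-enone and is indifferent to the remote enoate.

**Step 23**
Reactants: 34 cis-enone of ring B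
Product: 35 methyl (2E)-2-methyl-4-{(1R,5S)-4,6,6-trimethyl-5-[(1E)-3-oxobut-1-en-1-yl]cyclohex-3-en-1-yl}but-2-enoate (2,6-trans; C2 R, C6 S)
Conditions: NaOMe (0.2 equiv), MeOH, 25 °C, monitored; chromatography, cis epimer recycled
Reagents that add atoms: none
Why: Base-mediated vinylogous epimerisation at C6 through the extended dienolate, the equilibration that turns cis-α-irone into trans-α-irone, should favour the 2,6-trans enone (C6 arm pseudo-axial, C2 arm equatorial) and so sets C6' by thermodynamic control.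

**Step 24**
Reactants: 35 trans-enone of ring B; 25 vinylmagnesium bromide
Product: 36 methyl (2E)-4-{(1R,5S)-5-[(1E)-3-hydroxy-3-methylpenta-1,4-dien-1-yl]-4,6,6-trimethylcyclohex-3-en-1-yl}-2-methylbut-2-enoate (both carbinol epimers)
Conditions: vinylMgBr (1.2 equiv), THF, −78 °C; aq. NH4Cl
Reagents that add atoms: none
Why: Grignard 1,2-addition is much faster at the methyl ketone than at the α-methyl enoate at −78 °C, so the ester should survive.

**Step 25**
Reactants: 36 ring B vinyl carbinol
Product: 37 {(2E,4E)-5-[(1S,5R)-5-[(2E)-4-methoxy-3-methyl-4-oxobut-2-en-1-yl]-2,6,6-trimethylcyclohex-2-en-1-yl]-3-methylpenta-2,4-dien-1-yl}triphenylphosphonium bromide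
Conditions: PPh3·HBr, MeOH/CH2Cl2, 0 → 25 °C; crystallisation
Reagents that add atoms: triphenylphosphine hydrobromide, [Br-].[PH+](c1ccccc1)(c1ccccc1)c1ccccc1
Why: Phosphonium salt formation with allylic transposition, as in step 17, to which the ester is inert.

**Step 26**
Reactants: 37 ring B phosphonium bromide; 29 C30 aldehyde
Product: 38 methyl ester of the target (C2' arm ending in CO2Me in place of CH2OH), (2S,6R,2'R,6'S), all-E
Conditions: 1,2-epoxybutane, EtOH, 70 °C; then heptane, 90 °C (E/Z isomerisation)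
Reagents that add atoms: none
Why: The second Wittig olefination joins the two halves at C11'=C12' under neutral conditions that spare the ester and all four stereocentres, and thermal isomerisation gives the all-E polyene.

**Step 27**
Reactants: 38 C50 methyl ester
Product: 39 target, (2S,6R,2'R,6'S)-2-(3-methylbut-2-enyl)-2'-[(2E)-4-hydroxy-3-methylbut-2-enyl]-ε,ε-carotene
Conditions: DIBAL (iBu2AlH, 3 equiv), CH2Cl2, −78 °C; aq. KNaC4H4O6 (potassium sodium tartrate) work-up
Reagents that add atoms: none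
Why: DIBAL reduction of the isolated α,β-unsaturated methyl ester to the allylic alcohol at −78 °C should leave the polyene untouched and reveal the (E)-hydroxyprenyl arm.

**Compound list**
1 | (E)-4-acetoxy-2-methylbut-2-enal | CC(=O)OC/C=C(C)/C=O | starting material
2 | (2E)-3-methylpent-2-ene-1,4-diol (racemic) | CC(O)/C(C)=C/CO | intermediate
3 | (3E)-5-[(tert-butyldimethylsilyl)oxy]-3-methylpent-3-en-2-ol (racemic) | CC(O)/C(C)=C/CO[Si](C)(C)C(C)(C)C | intermediate
4 | (3E)-5-[(tert-butyldimethylsilyl)oxy]-3-methylpent-3-en-2-one | CC(=O)/C(C)=C/CO[Si](C)(C)C(C)(C)C | intermediate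
5 | (2S,3E)-5-[(tert-butyldimethylsilyl)oxy]-3-methylpent-3-en-2-ol | C[C@H](O)/C(C)=C/CO[Si](C)(C)C(C)(C)C | intermediate
6 | isobutyryl chloride | CC(C)C(=O)Cl | starting material
7 | (2S,3E)-5-[(tert-butyldimethylsilyl)oxy]-3-methylpent-3-en-2-yl 2-methylpropanoate | C[C@H](OC(=O)C(C)C)/C(C)=C/CO[Si](C)(C)C(C)(C)C | intermediate
8 | trimethylsilyl ketene acetal of 7 | C[C@H](OC(O[Si](C)(C)C)=C(C)C)/C(C)=C/CO[Si](C)(C)C(C)(C)C | intermediate (not isolated)
9 | trimethylsilyl (3R,4E)-3-{[(tert-butyldimethylsilyl)oxy]methyl}-2,2,4-trimethylhex-4-enoate | C[Si](C)(C)OC(=O)C(C)(C)[C@H](CO[Si](C)(C)C(C)(C)C)/C(C)=C/C | intermediate (not isolated)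
10 | (3R,4E)-3-{[(tert-butyldimethylsilyl)oxy]methyl}-2,2,4-trimethylhex-4-enoic acid | OC(=O)C(C)(C)[C@H](CO[Si](C)(C)C(C)(C)C)/C(C)=C/C | intermediate
11 | methyl (3R,4E)-3-{[(tert-butyldimethylsilyl)oxy]methyl}-2,2,4-trimethylhex-4-enoate | COC(=O)C(C)(C)[C@H](CO[Si](C)(C)C(C)(C)C)/C(C)=C/C | intermediate
12 | allylmagnesium bromide | C=CC[Mg]Br | starting material
13 | (6R,7E)-6-{[(tert-butyldimethylsilyl)oxy]methyl}-5,5,7-trimethylnona-1,7-dien-4-one (allyl ketone) | C=CCC(=O)C(C)(C)[C@H](CO[Si](C)(C)C(C)(C)C)/C(C)=C/C | intermediate (not isolated)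
14 | (6R,7E)-4-allyl-6-{[(tert-butyldimethylsilyl)oxy]methyl}-5,5,7-trimethylnona-1,7-dien-4-ol | C=CCC(O)(CC=C)C(C)(C)[C@H](CO[Si](C)(C)C(C)(C)C)/C(C)=C/C | intermediate
15 | methyl oxalate of 14 | COC(=O)C(=O)OC(CC=C)(CC=C)C(C)(C)[C@H](CO[Si](C)(C)C(C)(C)C)/C(C)=C/C | intermediate
16 | (6R,7E)-4-allyl-6-{[(tert-butyldimethylsilyl)oxy]methyl}-5,5,7-trimethylnona-1,7-diene (key-step precursor) | C=CCC(CC=C)C(C)(C)[C@H](CO[Si](C)(C)C(C)(C)C)/C(C)=C/C | intermediate
17 | tert-butyl{[(2R,3E)-2-[2-(cyclopent-3-en-1-yl)propan-2-yl]-3-methylpent-3-en-1-yl]oxy}dimethylsilane | C1C=CCC1C(C)(C)[C@H](CO[Si](C)(C)C(C)(C)C)/C(C)=C/C | intermediate (not isolated)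
18 | tert-butyl{[(1R,5S)-5-allyl-2,6,6-trimethylcyclohex-2-en-1-yl]methoxy}dimethylsilane (key-step product) | C=CC[C@H]1CC=C(C)[C@@H](CO[Si](C)(C)C(C)(C)C)C1(C)C | intermediate
19 | 2-methylbut-2-ene | CC=C(C)C | starting material
20 | tert-butyldimethyl{[(1R,5S)-2,6,6-trimethyl-5-(3-methylbut-2-en-1-yl)cyclohex-2-en-1-yl]methoxy}silane | CC(C)=CC[C@H]1CC=C(C)[C@@H](CO[Si](C)(C)C(C)(C)C)C1(C)C | intermediate
21 | [(1R,5S)-2,6,6-trimethyl-5-(3-methylbut-2-en-1-yl)cyclohex-2-en-1-yl]methanol | CC(C)=CC[C@H]1CC=C(C)[C@@H](CO)C1(C)C | intermediate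
22 | (1R,5S)-2,6,6-trimethyl-5-(3-methylbut-2-en-1-yl)cyclohex-2-ene-1-carbaldehyde | CC(C)=CC[C@H]1CC=C(C)[C@@H](C=O)C1(C)C | intermediate
23 | 1-(triphenylphosphoranylidene)propan-2-one | CC(=O)C=P(c1ccccc1)(c1ccccc1)c1ccccc1 | starting material
24 | (3E)-4-[(1R,5S)-2,6,6-trimethyl-5-(3-methylbut-2-en-1-yl)cyclohex-2-en-1-yl]but-3-en-2-one | CC(C)=CC[C@H]1CC=C(C)[C@@H](/C=C/C(C)=O)C1(C)C | intermediate
25 | vinylmagnesium bromide | C=C[Mg]Br | starting material
26 | (1E)-3-methyl-1-[(1R,5S)-2,6,6-trimethyl-5-(3-methylbut-2-en-1-yl)cyclohex-2-en-1-yl]penta-1,4-dien-3-ol (C3 epimers) | CC(C)=CC[C@H]1CC=C(C)[C@@H](/C=C/C(C)(O)C=C)C1(C)C | intermediate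
27 | ring A C20 phosphonium bromide | CC(C)=CC[C@H]1CC=C(C)[C@@H](/C=C/C(C)=C/C[P+](c2ccccc2)(c2ccccc2)c2ccccc2)C1(C)C.[Br-] | intermediate
28 | (2E,4E,6E)-2,7-dimethylocta-2,4,6-trienedial | O=C/C(C)=C/C=C/C=C(C)/C=O | starting material
29 | ring A C30 aldehyde (all-E) | CC(C)=CC[C@H]1CC=C(C)[C@@H](/C=C/C(C)=C/C=C/C(C)=C/C=C/C=C(C)/C=O)C1(C)C | intermediate
30 | methyl methacrylate | C=C(C)C(=O)OC | starting material
31 | methyl (2E)-4-[(1R,5R)-5-{[(tert-butyldimethylsilyl)oxy]methyl}-4,6,6-trimethylcyclohex-3-en-1-yl]-2-methylbut-2-enoate | COC(=O)/C(C)=C/C[C@H]1CC=C(C)[C@@H](CO[Si](C)(C)C(C)(C)C)C1(C)C | intermediate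
32 | methyl (2E)-4-[(1R,5R)-5-(hydroxymethyl)-4,6,6-trimethylcyclohex-3-en-1-yl]-2-methylbut-2-enoate | COC(=O)/C(C)=C/C[C@H]1CC=C(C)[C@@H](CO)C1(C)C | intermediate
33 | methyl (2E)-4-[(1R,5R)-5-formyl-4,6,6-trimethylcyclohex-3-en-1-yl]-2-methylbut-2-enoate | COC(=O)/C(C)=C/C[C@H]1CC=C(C)[C@@H](C=O)C1(C)C | intermediate
34 | ring B cis-enone (C2 R, C6 R) | COC(=O)/C(C)=C/C[C@H]1CC=C(C)[C@@H](/C=C/C(C)=O)C1(C)C | intermediate
35 | ring B trans-enone (C2 R, C6 S) | COC(=O)/C(C)=C/C[C@H]1CC=C(C)[C@H](/C=C/C(C)=O)C1(C)C | intermediate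
36 | ring B vinyl carbinol (carbinol epimers) | COC(=O)/C(C)=C/C[C@H]1CC=C(C)[C@H](/C=C/C(C)(O)C=C)C1(C)C | intermediate
37 | ring B C20 phosphonium bromide | COC(=O)/C(C)=C/C[C@H]1CC=C(C)[C@H](/C=C/C(C)=C/C[P+](c2ccccc2)(c2ccccc2)c2ccccc2)C1(C)C.[Br-] | intermediate
38 | C50 methyl ester, (2S,6R,2'R,6'S), all-E | CC(C)=CC[C@H]1CC=C(C)[C@@H](/C=C/C(C)=C/C=C/C(C)=C/C=C/C=C(C)/C=C/C=C(C)/C=C/[C@H]2C(C)=CC[C@H](C/C=C(\C)C(=O)OC)C2(C)C)C1(C)C | intermediate
39 | CNP0304855.1, (2S,6R,2'R,6'S) | CC(C)=CC[C@H]1CC=C(C)[C@@H](/C=C/C(C)=C/C=C/C(C)=C/C=C/C=C(C)/C=C/C=C(C)/C=C/[C@H]2C(C)=CC[C@H](C/C=C(\C)CO)C2(C)C)C1(C)C | target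

**Step count.** Total: 27 steps. Longest linear sequence: 20 steps (1–18, 26, 27; the ring B branch 1–11, 19–27 is equally long).

**Steps most likely to fail**

1. Step 11. What may go wrong: the two allyl groups close on each other and the five-membered ring is not reopened fast enough, or the six-ring closure engages the wrong allyl group (poor diastereotopic-group selectivity). Fallback, from 11 back to 18: ester 11 is converted with Me2AlN(OMe)Me (from AlMe3 and MeNHOMe·HCl) into Weinreb amide F1. One equivalent of allylMgBr at −78 °C then gives allyl ketone 13, isolated in this case because the magnesium chelate of the tetrahedral adduct holds until work-up. Ketone 13 carries a single allyl group, so ring-closing metathesis with second-generation Grubbs catalyst (H2IMes)(PCy3)Cl2Ru=CHPh can only form the six-membered ring and gives cyclohexenone F2. AllylMgBr/CeCl3 then gives ring tertiary alcohol F3, and n-BuLi/methyl chlorooxoacetate gives ring oxalate F4. Bu3SnH/AIBN generates the ring C2 radical, which should take up hydrogen from the face away from the C6 silyloxymethyl group, placing the allyl cis to C6 and giving 18. C2 is then set by hydrogen-atom transfer on the ring and not by group selection.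

2. Step 10. What may go wrong: thermal elimination of the crowded tertiary oxalate before C–O homolysis, or intramolecular hydrogen transfer in the C2 radical that shifts the butenyl alkene. Fallback, from 11 back to 16, builds the CH(allyl)2 carbon without a tertiary alcohol: LiAlH4 reduces 11 to primary alcohol F5 and Dess–Martin oxidation gives neopentyl aldehyde F6. Knoevenagel condensation with dimethyl malonate (TiCl4, pyridine) gives alkylidene malonate F7, and conjugate addition of allylMgBr with catalytic CuBr·SMe2 gives allyl malonate F8. Krapcho demethoxycarbonylation (LiCl, wet DMSO, 150 °C) gives mono-ester F9, DIBAL (iBu2AlH) at −78 °C gives aldehyde F10, and Wittig methylenation (Ph3P=CH2) turns the second arm into an allyl group to give 16. The transient stereocentre at C2 in F8–F10 is of no consequence, because both arms end as allyl.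

3. Step 15. What may go wrong: slow olefination of the hindered aldehyde, with loss of the cis relationship through enolisation at C6 (the trans epimer is the more stable one) or migration of the ring alkene into conjugation. Fallback, from 21 back to 27, never places a carbonyl at C7: Mitsunobu reaction of 21 with 1-phenyl-1H-tetrazole-5-thiol (PPh3, DIAD) gives tetrazolyl sulfide F11, and (NH4)6Mo7O24/H2O2 oxidises it to tetrazolyl sulfone F12. Julia–Kocienski olefination (KN(SiMe3)2, THF, −78 °C) with aldehyde 1 gives dienyl acetate F13, and PPh3·HBr converts this allylic acetate directly into phosphonium salt 27.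

**Further compounds**
F1 | step 11 | (3R,4E)-3-{[(tert-butyldimethylsilyl)oxy]methyl}-N-methoxy-N,2,2,4-tetramethylhex-4-enamide | CON(C)C(=O)C(C)(C)[C@H](CO[Si](C)(C)C(C)(C)C)/C(C)=C/C
F2 | step 11 | (3R)-3-{[(tert-butyldimethylsilyl)oxy]methyl}-2,2,4-trimethylcyclohex-4-en-1-one | O=C1CC=C(C)[C@@H](CO[Si](C)(C)C(C)(C)C)C1(C)C
F3 | step 11 | (5R)-1-allyl-5-{[(tert-butyldimethylsilyl)oxy]methyl}-4,6,6-trimethylcyclohex-3-en-1-ol (either C1 epimer) | C=CCC1(O)CC=C(C)[C@@H](CO[Si](C)(C)C(C)(C)C)C1(C)C
F4 | step 11 | methyl oxalate of F3 | COC(=O)C(=O)OC1(CC=C)CC=C(C)[C@@H](CO[Si](C)(C)C(C)(C)C)C1(C)C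
F5 | step 10 | (3R,4E)-3-{[(tert-butyldimethylsilyl)oxy]methyl}-2,2,4-trimethylhex-4-en-1-ol | OCC(C)(C)[C@H](CO[Si](C)(C)C(C)(C)C)/C(C)=C/C
F6 | step 10 | (3R,4E)-3-{[(tert-butyldimethylsilyl)oxy]methyl}-2,2,4-trimethylhex-4-enal | O=CC(C)(C)[C@H](CO[Si](C)(C)C(C)(C)C)/C(C)=C/C
F7 | step 10 | dimethyl 2-[(3R,4E)-3-{[(tert-butyldimethylsilyl)oxy]methyl}-2,2,4-trimethylhex-4-en-1-ylidene]malonate | COC(=O)C(C(=O)OC)=CC(C)(C)[C@H](CO[Si](C)(C)C(C)(C)C)/C(C)=C/C
F8 | step 10 | dimethyl 2-[(6R,7E)-6-{[(tert-butyldimethylsilyl)oxy]methyl}-5,5,7-trimethylnona-1,7-dien-4-yl]malonate (C4 epimers) | COC(=O)C(C(=O)OC)C(CC=C)C(C)(C)[C@H](CO[Si](C)(C)C(C)(C)C)/C(C)=C/C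
F9 | step 10 | methyl (5R,6E)-3-allyl-5-{[(tert-butyldimethylsilyl)oxy]methyl}-4,4,6-trimethyloct-6-enoate (C3 epimers) | COC(=O)CC(CC=C)C(C)(C)[C@H](CO[Si](C)(C)C(C)(C)C)/C(C)=C/C
F10 | step 10 | (5R,6E)-3-allyl-5-{[(tert-butyldimethylsilyl)oxy]methyl}-4,4,6-trimethyloct-6-enal (C3 epimers) | O=CCC(CC=C)C(C)(C)[C@H](CO[Si](C)(C)C(C)(C)C)/C(C)=C/C
F11 | step 15 | 1-phenyl-5-({[(1R,5S)-2,6,6-trimethyl-5-(3-methylbut-2-en-1-yl)cyclohex-2-en-1-yl]methyl}sulfanyl)-1H-tetrazole | CC(C)=CC[C@H]1CC=C(C)[C@@H](CSc2nnnn2-c2ccccc2)C1(C)C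
F12 | step 15 | 1-phenyl-5-({[(1R,5S)-2,6,6-trimethyl-5-(3-methylbut-2-en-1-yl)cyclohex-2-en-1-yl]methyl}sulfonyl)-1H-tetrazole | CC(C)=CC[C@H]1CC=C(C)[C@@H](CS(=O)(=O)c2nnnn2-c2ccccc2)C1(C)C
F13 | step 15 | (2E,4E)-3-methyl-5-[(1R,5S)-2,6,6-trimethyl-5-(3-methylbut-2-en-1-yl)cyclohex-2-en-1-yl]penta-2,4-dien-1-yl acetate | CC(C)=CC[C@H]1CC=C(C)[C@@H](/C=C/C(C)=C/COC(C)=O)C1(C)C
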